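**Strategy**

1. The target is a 2-methyl-1,4-naphthoquinone that carries at C3 a C40 chain of eight prenyl units; the second unit is saturated (7'R) and the alkenes at 2', 10', 14', 18', 22' and 26' are E.
2. Enabling feature: in the quinone ring, C2 (methyl) and C3 (the C1' methylene) lie between the C1 and C4 carbonyls, and the fused benzo ring (C4a to C8a) is unsubstituted. C2=C3 therefore maps onto a 2-alkyne, C1 with the benzo ring onto a phenylcarbene and C4 onto one CO, and either alkyne orientation gives the same quinone.
3. Cuts: first C1–C2, C3–C4 and C4–C4a of the quinone ring (benzannulation of a C43 skipped enyne); then C4'–C5' (C35 alkyl sulfone plus C8 enyne bromide) and the propargylic bond of the C8 piece; then C12–C13 of the C35 unit (C20 allyl sulfone plus C15 allylic bromide).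
4. Forward: the chain is joined linearly, C20 + C15 and then C35 + C8; the only ring formed, the quinone ring, is closed last onto the phenyl ring supplied by phenyllithium.
5. Stereochemistry: the single stereocentre comes from Ru-(R)-BINAP hydrogenation of the 2,3-alkene of all-E-heptaprenol. Four E alkenes are bought with geranylgeraniol and farnesol, two are made by E-selective SeO2 oxidations, and all later C–C bond formations are SN2 reactions that leave them alone.

Key step: step 18

Remark: unprimed locants are those of the naphthoquinone, primed locants count the chain from the ring, heptaprenyl compounds are numbered from the heteroatom-bearing C1, and geranylgeraniol and farnesol are taken as the commercial all-E isomers.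

**Route**

Step 1
Reactants: 1 all-E-geranylgeraniol
Product: 2 all-E-geranylgeranyl bromide
Conditions: PBr3 (0.4 equiv), Et2O, −10 to 0 °C
Reagents that add atoms: phosphorus tribromide, BrP(Br)Br
Why: Bromination of a primary allylic alcohol with PBr3 proceeds by SN2 attack of bromide on the phosphite ester, and at this temperature the 2E alkene should neither migrate nor isomerise.

Step 2
Reactants: 2 all-E-geranylgeranyl bromide
Product: 3 all-E-geranylgeranyl phenyl sulfone
Conditions: PhSO2Na (1.5 equiv), DMF–THF, 20 °C
Reagents that add atoms: sodium benzenesulfinate (PhSO2Na), [Na+].[O-]S(=O)c1ccccc1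
Why: SN2 S-alkylation of the ambident sulfinate by the soft primary allylic bromide in a dipolar aprotic medium should give the allyl phenyl sulfone with all alkenes unchanged.

Step 3
Reactants: 4 (2E,6E)-farnesol
Product: 5 (2E,6E)-farnesyl tert-butyldimethylsilyl ether
Conditions: TBSCl, imidazole, DMF, 20 °C
Reagents that add atoms: tert-butyldimethylsilyl chloride (TBSCl), CC(C)(C)[Si](C)(C)Cl
Why: Imidazole-promoted silylation of a primary alcohol is routine, and a silyl ether is chosen because it tolerates SeO2 and the sulfonyl carbanion and, unlike an allylic ester, is not ionised by zerovalent palladium in step 7.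

Step 4
Reactants: 5 (2E,6E)-farnesyl tert-butyldimethylsilyl ether
Product: 6 (2E,6E,10E)-12-hydroxyfarnesyl tert-butyldimethylsilyl ether
Conditions: SeO2 (0.3 equiv), t-BuOOH (2.5 equiv), salicylic acid (0.1 equiv), CH2Cl2, 0 to 20 °C
Reagents that add atoms: selenium dioxide, O=[Se]=O (oxygen donor); tert-butyl hydroperoxide, CC(C)(C)OO (re-oxidant that supplies the oxygen in the end)
Why: Riley-type allylic oxidation (ene reaction of SeO2, then [2,3]-sigmatropic shift) should occur at the terminal, most accessible trisubstituted alkene and at the methyl trans to the chain, giving the E allylic alcohol when the reaction is stopped before over-oxidation to the enal becomes important.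

Step 5
Reactants: 6 (2E,6E,10E)-12-hydroxyfarnesyl tert-butyldimethylsilyl ether
Product: 7 (2E,6E,10E)-12-bromofarnesyl tert-butyldimethylsilyl ether
Conditions: CBr4, PPh3, CH2Cl2, 0 °C
Reagents that add atoms: carbon tetrabromide, BrC(Br)(Br)Br
Why: The Appel reaction replaces the primary allylic hydroxyl by bromide through SN2 displacement of the oxyphosphonium group under neutral conditions, which should spare the silyl ether and keep the 10E geometry.

Step 6
Reactants: 3 all-E-geranylgeranyl phenyl sulfone, 7 (2E,6E,10E)-12-bromofarnesyl tert-butyldimethylsilyl ether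
Product: 9 C35 sulfone silyl ether (all-E-heptaprenyl tert-butyldimethylsilyl ether bearing PhSO2 at C13; racemic at C13), via lithiated sulfone 8 (not isolated)
Conditions: n-BuLi (1.0 equiv), THF–DMPU, −78 °C; then 7, −78 to −40 °C
Reagents that add atoms: none
Why: In this Biellmann coupling the allylic sulfonyl carbanion is alkylated at its α-carbon by the primary allylic bromide in an SN2 reaction, joining C20 and C15 head to tail without moving any alkene, and the racemic sulfone-bearing centre is erased in step 7.

Step 7
Reactants: 9 C35 sulfone silyl ether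
Product: 10 all-E-heptaprenyl tert-butyldimethylsilyl ether
Conditions: PdCl2(dppp) (5 mol%), LiBHEt3 (2.5 equiv), THF, 0 °C
Reagents that add atoms: none
Why: In this palladium-catalysed hydride desulfonylation of an allylic sulfone, zerovalent palladium formed in situ ionises the allylic C–S bond and hydride is delivered to the less substituted terminus of the π-allyl complex, so the trisubstituted alkene should stay in place as the E isomer while the silyl ether is inert.

Step 8
Reactants: 10 all-E-heptaprenyl tert-butyldimethylsilyl ether
Product: 11 all-E-heptaprenol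
Conditions: Bu4NF, THF, 0 to 20 °C
Reagents that add atoms: none
Why: Fluoride-induced cleavage of the Si–O bond (standard desilylation) frees the allylic hydroxyl that must direct the hydrogenation.

Step 9
Reactants: 11 all-E-heptaprenol
Product: 12 (3S)-2,3-dihydro-all-E-heptaprenol
Conditions: Ru(OAc)2[(R)-BINAP] (0.5 mol%), H2 (100 atm), MeOH–CH2Cl2, 20 °C
Reagents that add atoms: none
Why: In this Noyori asymmetric hydrogenation the hydroxyl group binds to the divalent ruthenium centre so that only the 2,3-alkene is reduced, and with (R)-BINAP an E allylic alcohol should receive hydrogen on the face that gives the 3S product (the sense in which geraniol gives (S)-citronellol), which sets the only stereocentre while the six remote alkenes stay untouched.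

Step 10
Reactants: 12 (3S)-2,3-dihydro-all-E-heptaprenol
Product: 13 (3S)-2,3-dihydro-all-E-heptaprenyl iodide
Conditions: I2, PPh3, imidazole, CH2Cl2, 0 to 20 °C
Reagents that add atoms: iodine, II
Why: Appel-type iodination replaces the primary hydroxyl by iodide through SN2 displacement two carbons away from the stereocentre, which is therefore not affected.

Step 11
Reactants: 13 (3S)-2,3-dihydro-all-E-heptaprenyl iodide
Product: 14 (3S)-2,3-dihydro-all-E-heptaprenyl phenyl sulfone
Conditions: PhSO2Na (2 equiv), DMF–THF, 60 °C
Reagents that add atoms: sodium benzenesulfinate (PhSO2Na), [Na+].[O-]S(=O)c1ccccc1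
Why: SN2 S-alkylation of the sulfinate by the primary iodide should give the alkyl phenyl sulfone, with the C3 stereocentre a spectator.

Step 12
Reactants: 15 prenyl bromide (1-bromo-3-methylbut-2-ene), 16 1-propynylmagnesium bromide
Product: 17 2-methylhept-2-en-5-yne
Conditions: CuCl (5 mol%), THF, 0 to 40 °C
Reagents that add atoms: none
Why: Copper-catalysed coupling of an alkynylmagnesium halide with a primary allylic bromide is expected to proceed mainly by SN2 attack at the unhindered CH2 terminus and to give the skipped (1,4-) enyne.

Step 13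
Reactants: 17 2-methylhept-2-en-5-yne
Product: 18 (2E)-2-methylhept-2-en-5-yn-1-ol
Conditions: SeO2 (0.3 equiv), t-BuOOH (2 equiv), CH2Cl2, 0 to 20 °C
Reagents that add atoms: selenium dioxide, O=[Se]=O (oxygen donor); tert-butyl hydroperoxide, CC(C)(C)OO (re-oxidant that supplies the oxygen in the end)
Why: Riley-type allylic oxidation should engage the alkene far faster than the alkyne and functionalise the position next to the more substituted alkene carbon, that is the methyl trans to the chain and not the doubly activated C4 methylene, giving the E allylic alcohol.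

Step 14
Reactants: 18 (2E)-2-methylhept-2-en-5-yn-1-ol
Product: 19 (2E)-1-bromo-2-methylhept-2-en-5-yne
Conditions: PBr3 (0.4 equiv), Et2O, −10 °C
Reagents that add atoms: phosphorus tribromide, BrP(Br)Br
Why: PBr3 bromination of the primary allylic alcohol (SN2 on the phosphite ester) at low temperature should retain the E alkene and leave the alkyne alone.

Step 15
Reactants: 14 (3S)-2,3-dihydro-all-E-heptaprenyl phenyl sulfone, 19 (2E)-1-bromo-2-methylhept-2-en-5-yne
Product: 21 C43 enyne sulfone (PhSO2 at C5'; both epimers at C5'; methyl-bearing C7' S), via lithiated sulfone 20 (not isolated)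
Conditions: n-BuLi (1.05 equiv), THF–DMPU, −78 °C; then 19 (1.2 equiv), −78 to −40 °C
Reagents that add atoms: none
Why: SN2 alkylation of the α-sulfonyl carbanion by the primary allylic bromide forms the C4'–C5' bond, should outrun proton transfer from the skipped enyne methylene at −78 °C, and leaves the sulfonyl group on a non-allylic carbon from which it can be removed without regiochemical ambiguity.

Step 16
Reactants: 21 C43 enyne sulfone
Product: 22 C43 skipped enyne (7'R; 2'E and all other alkenes E; 2-alkyne terminus)
Conditions: Na(Hg) (6% Na), Na2HPO4, MeOH–THF, −20 to 0 °C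
Reagents that add atoms: none
Why: Reductive desulfonylation by electron transfer from Na(Hg) in phosphate-buffered methanol cleaves the alkyl C–S bond without reducing the isolated alkyne or the alkenes and without base-induced enyne isomerisation, and the stereocentre is not involved, its descriptor changing from S to R only because the CIP ranking of its two chain arms is reversed.

Step 17
Reactants: 23 chromium hexacarbonyl Cr(CO)6, 24 phenyllithium
Product: 26 pentacarbonyl[methoxy(phenyl)carbene]chromium (CO)5Cr=C(OMe)Ph, via lithium acyl chromate 25 (not isolated)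
Conditions: PhLi, Et2O, 0 to 20 °C; then Me3OBF4, CH2Cl2, 0 °C
Reagents that add atoms: trimethyloxonium tetrafluoroborate (Me3OBF4), C[O+](C)C.F[B-](F)(F)F
Why: In this Fischer carbene synthesis phenyllithium adds to a carbonyl ligand of Cr(CO)6 to give the acyl chromate, whose oxygen is methylated by the hard oxonium salt to the stable methoxy(phenyl)carbene complex of zerovalent chromium.

Step 18
Reactants: 22 C43 skipped enyne, 26 pentacarbonyl[methoxy(phenyl)carbene]chromium
Product: 29 CNP0107344.1 (target naphthoquinone), via 2-alkyl-4-methoxy-3-methyl-1-naphthol Cr(CO)3 complex 27 (not isolated), via 3-alkyl-4-methoxy-2-methyl-1-naphthol Cr(CO)3 complex 28 (not isolated)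
Conditions: 26 (1.5 equiv), t-BuOMe, 55 °C, argon; then (NH4)2Ce(NO3)6 (excess), MeCN–H2O, 0 to 20 °C
Reagents that add atoms: water, O
Why: Heating releases one CO ligand from 26, the alkyne of 22 coordinates and inserts into the Cr=C bond to give a vinylcarbene, CO insertion gives a chromium-bound vinylketene, and 6π electrocyclisation onto an ortho carbon of the phenyl group followed by enolisation gives the 4-methoxy-1-naphthol Cr(CO)3 complexes 27 and 28, which (NH4)2Ce(NO3)6 demetalates and oxidises, with loss of methanol, to the 1,4-quinone. The closest known reaction type is the Dötz benzannulation of aryl(alkoxy)carbene complexes of zerovalent chromium with internal alkynes followed by oxidative work-up, which is established for 2-alkynes that carry a skipped alkene. The one ring that closes, the quinone ring C1–C2–C3–C4–C4a–C8a, arises in a formal [3+2+1] mode (carbene carbon with the ipso and ortho carbons of phenyl, the two alkyne carbons, one CO), the bonds C1–C2 and C3–C4 being made by the two insertions and the last bond, C4–C4a, by the electrocyclisation. No stereocentre is formed, and because the medium is neutral and neither an allyl cation nor a hydroquinone anion is ever present, C7' and the E geometry of the 2' alkene and of the five remote alkenes should be untouched and neither chromanol formation nor O-alkylation can intervene. The selectivity needed is chemoselectivity only: the alkyne must react in preference to the seven trisubstituted alkenes, which do not add to this carbene at 55 °C and cannot be reached intramolecularly across the 1,4-enyne spacing, and phenol formation with CO insertion is favoured over indene, furan or cyclobutenone formation by the chromium methoxy(phenyl)carbene in a weakly coordinating ether. The orientation of alkyne insertion does not matter, since 27 and 28 differ only in which oxygen carries the methyl group and the unsubstituted benzo ring makes their quinones identical.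

**Compound list**

1 | all-E-geranylgeraniol | CC(C)=CCC/C(C)=C/CC/C(C)=C/CC/C(C)=C/CO | starting material
2 | all-E-geranylgeranyl bromide | CC(C)=CCC/C(C)=C/CC/C(C)=C/CC/C(C)=C/CBr | intermediate
3 | all-E-geranylgeranyl phenyl sulfone | CC(C)=CCC/C(C)=C/CC/C(C)=C/CC/C(C)=C/CS(=O)(=O)c1ccccc1 | intermediate
4 | (2E,6E)-farnesol | CC(C)=CCC/C(C)=C/CC/C(C)=C/CO | starting material
5 | (2E,6E)-farnesyl tert-butyldimethylsilyl ether | CC(C)=CCC/C(C)=C/CC/C(C)=C/CO[Si](C)(C)C(C)(C)C | intermediate
6 | (2E,6E,10E)-12-hydroxyfarnesyl tert-butyldimethylsilyl ether | OC/C(C)=C/CC/C(C)=C/CC/C(C)=C/CO[Si](C)(C)C(C)(C)C | intermediate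
7 | (2E,6E,10E)-12-bromofarnesyl tert-butyldimethylsilyl ether | BrC/C(C)=C/CC/C(C)=C/CC/C(C)=C/CO[Si](C)(C)C(C)(C)C | intermediate
8 | lithiated geranylgeranyl phenyl sulfone (lithium on the sulfone-bearing C1; formed in the flask) | CC(C)=CCC/C(C)=C/CC/C(C)=C/CC/C(C)=C/C([Li])S(=O)(=O)c1ccccc1 | intermediate
9 | C35 sulfone silyl ether (all-E-heptaprenyl tert-butyldimethylsilyl ether with PhSO2 at C13, racemic there) | CC(C)=CCC/C(C)=C/CC/C(C)=C/CC/C(C)=C/C(S(=O)(=O)c1ccccc1)C/C(C)=C/CC/C(C)=C/CC/C(C)=C/CO[Si](C)(C)C(C)(C)C | intermediate
10 | all-E-heptaprenyl tert-butyldimethylsilyl ether | CC(C)=CCC/C(C)=C/CC/C(C)=C/CC/C(C)=C/CC/C(C)=C/CC/C(C)=C/CC/C(C)=C/CO[Si](C)(C)C(C)(C)C | intermediate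
11 | all-E-heptaprenol | CC(C)=CCC/C(C)=C/CC/C(C)=C/CC/C(C)=C/CC/C(C)=C/CC/C(C)=C/CC/C(C)=C/CO | intermediate
12 | (3S)-2,3-dihydro-all-E-heptaprenol | CC(C)=CCC/C(C)=C/CC/C(C)=C/CC/C(C)=C/CC/C(C)=C/CC/C(C)=C/CC[C@H](C)CCO | intermediate
13 | (3S)-2,3-dihydro-all-E-heptaprenyl iodide | CC(C)=CCC/C(C)=C/CC/C(C)=C/CC/C(C)=C/CC/C(C)=C/CC/C(C)=C/CC[C@H](C)CCI | intermediate
14 | (3S)-2,3-dihydro-all-E-heptaprenyl phenyl sulfone | CC(C)=CCC/C(C)=C/CC/C(C)=C/CC/C(C)=C/CC/C(C)=C/CC/C(C)=C/CC[C@H](C)CCS(=O)(=O)c1ccccc1 | intermediate
15 | prenyl bromide (1-bromo-3-methylbut-2-ene) | CC(C)=CCBr | starting material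
16 | 1-propynylmagnesium bromide | CC#C[Mg]Br | starting material
17 | 2-methylhept-2-en-5-yne | CC#CCC=C(C)C | intermediate
18 | (2E)-2-methylhept-2-en-5-yn-1-ol | CC#CC/C=C(C)/CO | intermediate
19 | (2E)-1-bromo-2-methylhept-2-en-5-yne | CC#CC/C=C(C)/CBr | intermediate
20 | lithiated (3S)-2,3-dihydroheptaprenyl phenyl sulfone (lithium on C1; formed in the flask) | CC(C)=CCC/C(C)=C/CC/C(C)=C/CC/C(C)=C/CC/C(C)=C/CC/C(C)=C/CC[C@H](C)CC([Li])S(=O)(=O)c1ccccc1 | intermediate
21 | C43 enyne sulfone (PhSO2 at C5', both epimers there; C7' S; all alkenes E) | CC(C)=CCC/C(C)=C/CC/C(C)=C/CC/C(C)=C/CC/C(C)=C/CC/C(C)=C/CC[C@H](C)CC(S(=O)(=O)c1ccccc1)C/C(C)=C/CC#CC | intermediate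
22 | C43 skipped enyne (7'R; all alkenes E) | CC(C)=CCC/C(C)=C/CC/C(C)=C/CC/C(C)=C/CC/C(C)=C/CC/C(C)=C/CC[C@H](C)CCC/C(C)=C/CC#CC | intermediate
23 | chromium hexacarbonyl, Cr(CO)6 | O=C=[Cr](=C=O)(=C=O)(=C=O)(=C=O)=C=O | starting material
24 | phenyllithium | [Li]c1ccccc1 | starting material
25 | lithium benzoylpentacarbonylchromate, Li[(CO)5CrC(O)Ph] (formed in the flask) | [Li+].[O-]C(c1ccccc1)=[Cr](=C=O)(=C=O)(=C=O)(=C=O)=C=O | intermediate
26 | pentacarbonyl[methoxy(phenyl)carbene]chromium, (CO)5Cr=C(OMe)Ph, zerovalent chromium | COC(c1ccccc1)=[Cr](=C=O)(=C=O)(=C=O)(=C=O)=C=O | intermediate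
27 | 2-alkyl-4-methoxy-3-methyl-1-naphthol Cr(CO)3 complex (chain next to OH; Cr(CO)3 bound η6 to the oxygenated ring, written as a separate fragment; formed in the flask) | CC(C)=CCC/C(C)=C/CC/C(C)=C/CC/C(C)=C/CC/C(C)=C/CC/C(C)=C/CC[C@H](C)CCC/C(C)=C/Cc1c(C)c(OC)c2ccccc2c1O.O=C=[Cr](=C=O)=C=O | intermediate
28 | 3-alkyl-4-methoxy-2-methyl-1-naphthol Cr(CO)3 complex (chain next to OMe; Cr(CO)3 bound η6 to the oxygenated ring, written as a separate fragment; formed in the flask) | CC(C)=CCC/C(C)=C/CC/C(C)=C/CC/C(C)=C/CC/C(C)=C/CC/C(C)=C/CC[C@H](C)CCC/C(C)=C/Cc1c(C)c(O)c2ccccc2c1OC.O=C=[Cr](=C=O)=C=O | intermediate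
29 | CNP0107344.1, 2-methyl-3-[(7'R)-all-E-chain]-1,4-naphthoquinone | CC(C)=CCC/C(C)=C/CC/C(C)=C/CC/C(C)=C/CC/C(C)=C/CC/C(C)=C/CC[C@H](C)CCC/C(C)=C/CC1=C(C)C(=O)c2ccccc2C1=O | target

**Step count and risks**

Total step count: 18. Longest linear sequence: 12 steps (from farnesol 4: steps 3, 4, 5, 6, 7, 8, 9, 10, 11, 15, 16, 18).

Steps most likely to fail:

Step 18. The carbene complex may decompose thermally before the bulky, lipophilic alkyne inserts. CO insertion may be incomplete, diverting material to indene, furan or cyclobutenone products. The polyene may suffer oxidative damage during the (NH4)2Ce(NO3)6 work-up. The fallback gives up ring construction on the chain and instead couples the C35 sulfone to a protected menadiol unit that already carries the first prenyl unit. It sets out from sulfone 14 and returns at 29. Purchased 2-bromo-1,4-dimethoxy-3-methylnaphthalene (COc1c(C)c(Br)c(OC)c2ccccc12) is converted with Mg in THF into (1,4-dimethoxy-3-methyl-2-naphthyl)magnesium bromide F1, which is allylated with prenyl bromide 15 under CuI catalysis to 1,4-dimethoxy-2-methyl-3-prenylnaphthalene F2. SeO2/t-BuOOH oxidation gives the E allylic alcohol F3 and CBr4/PPh3 the E allylic bromide F4. Lithiated sulfone 20, made from 14 as in step 15, is alkylated with F4 to the chain sulfone F5. Na(Hg)/Na2HPO4 removes the sulfonyl group to give the 1,4-dimethoxynaphthalene F6, and (NH4)2Ce(NO3)6 in aqueous MeCN at 0 °C oxidatively demethylates F6 to 29.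

Step 13. Over-oxidation to the enal, competing propargylic oxidation at the doubly activated methylene and evaporative loss of the small enyne may erode the throughput. The fallback brings the oxygen and the E alkene in from the start. It sets out from 1-propynylmagnesium bromide 16 and returns at 18. Purchased 2-methyl-2-vinyloxirane (isoprene monoxide, CC1(C=C)CO1) is opened in the SN2′ sense with concomitant oxidation by CuCl2/LiCl to (2E)-4-chloro-2-methylbut-2-enal F7. Luche reduction (NaBH4, CeCl3·7H2O, MeOH, 0 °C) gives (2E)-4-chloro-2-methylbut-2-en-1-ol F8. CuCl-catalysed coupling of F8 with an excess of 16, the first equivalent being consumed by the hydroxyl group, gives enynol 18.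

Step 9. The catalyst may be poisoned by traces of sulfur, palladium or boron from steps 6 to 8, the lipophilic substrate may be poorly soluble in the methanolic medium, and alkene migration at insufficient hydrogen pressure may erode the enantioselectivity. The fallback sets the stereocentre by conjugate reduction of the enal instead of directed hydrogenation. It sets out from 11 and returns at 12. MnO2 in CH2Cl2 oxidises 11 to all-E-heptaprenal F9. Iminium-catalysed asymmetric transfer hydrogenation with a Hantzsch ester, using the enantiomer of the chiral amine salt catalyst that turns citral into (S)-citronellal, gives (3S)-2,3-dihydroheptaprenal F10. NaBH4 in EtOH reduces F10 to 12.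

**Further compounds**

F1 | step 18 | (1,4-dimethoxy-3-methyl-2-naphthyl)magnesium bromide | COc1c(C)c([Mg]Br)c(OC)c2ccccc12
F2 | step 18 | 1,4-dimethoxy-2-methyl-3-(3-methylbut-2-enyl)naphthalene | COc1c(C)c(CC=C(C)C)c(OC)c2ccccc12
F3 | step 18 | (2E)-4-(1,4-dimethoxy-3-methyl-2-naphthyl)-2-methylbut-2-en-1-ol | COc1c(C)c(C/C=C(C)/CO)c(OC)c2ccccc12
F4 | step 18 | 2-[(2E)-4-bromo-3-methylbut-2-enyl]-1,4-dimethoxy-3-methylnaphthalene | COc1c(C)c(C/C=C(C)/CBr)c(OC)c2ccccc12
F5 | step 18 | chain sulfone: 1,4-dimethoxy-3-methylnaphthalene carrying at C2 the full chain with PhSO2 at C5' (both epimers), C7' S | CC(C)=CCC/C(C)=C/CC/C(C)=C/CC/C(C)=C/CC/C(C)=C/CC/C(C)=C/CC[C@H](C)CC(S(=O)(=O)c1ccccc1)C/C(C)=C/Cc1c(C)c(OC)c2ccccc2c1OC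
F6 | step 18 | 1,4-dimethoxy-2-methyl-3-[(7'R)-all-E-chain]naphthalene (dimethyl ether of the target hydroquinone) | CC(C)=CCC/C(C)=C/CC/C(C)=C/CC/C(C)=C/CC/C(C)=C/CC/C(C)=C/CC[C@H](C)CCC/C(C)=C/Cc1c(C)c(OC)c2ccccc2c1OC
F7 | step 13 | (2E)-4-chloro-2-methylbut-2-enal | O=C/C(C)=C/CCl
F8 | step 13 | (2E)-4-chloro-2-methylbut-2-en-1-ol | OC/C(C)=C/CCl
F9 | step 9 | all-E-heptaprenal | CC(C)=CCC/C(C)=C/CC/C(C)=C/CC/C(C)=C/CC/C(C)=C/CC/C(C)=C/CC/C(C)=C/C=O
F10 | step 9 | (3S)-2,3-dihydro-all-E-heptaprenal | CC(C)=CCC/C(C)=C/CC/C(C)=C/CC/C(C)=C/CC/C(C)=C/CC/C(C)=C/CC[C@H](C)CC=O
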